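The earlier runs and the new flask are simulated for an exercise; the scatter is artificial.

The dawn run, charged with the same Z as the flask, had 54 % of its Z left at 10.0 min, and I worked from that fraction left, not from a fraction made.

| flask | Z | J | remark | time |
|---|---|---|---|---|
| winter | 0.050 M | 0.50 equiv (fed, over 15 min) | run made earlier |  |
| dawn | 0.050 M | 2 equiv (fed, over 15 min) | run made earlier |  |
| autumn | 0.025 M | 1 equiv (fed, over 15 min) | run made earlier |  |
| flask | 0.050 M | 1.00 equiv (fed, over 15 min) |  | 15 min |

- winter (time / min: Z / %, L / %): 0.667: 102, 0; 1.50: 99, 2; 4.00: 99, 5; 10.0: 85, 12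
- dawn (time / min: Z / %, L / %): 0.667: 100, 0; 1.50: 98, 3; 4.00: 87, 11; 10.0: 54, 42
- autumn (time / min: Z / %, L / %): 2.50: 97, 1; 5.00: 92, 4; 6.00: 92, 9; 10.0: 84, 17

(standard deviation of a reading: 1.5 percentage points)

- the earlier runs do not show how much of J is bound; that part of a forecast is a guess

- part of the Z that has reacted at 15 min
- share of the unused J that is free and not bound as G, at 15 min

I counted exposure as minutes of one full equivalent of J met by Z. The steady feed in dawn had given 6.67 min of it, and from this I took the J spent, reckoned by hand as the fraction reacted times a third of the time, or 1.53 min. The natural logarithm of one over the fraction left, per minute of net exposure, my fade constant, a pseudo-first-order constant for this Z charge, came to 0.120 min⁻¹ as read from that one scattered reading.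

The flask's feed gave 7.50 min. With nothing spent, that meant 59.4 % reacted; the spent J reckoned from this figure came out too large, and the next pass gave 42.0 %. The spent J was my weak link, so I reforged it from the mean of the two passes and committed to 44.9 %.

The forecast said 42 % (35 % to 49 %), lower than mine, and 85 % free (55 % to 98 %), since “the rate shows no saturation in J, so binding looks weak”.

The flask gave 42.0 % reacted and 63.2 % free, 22 percentage points below the forecast's share, with 0.0104 M of G standing.

    J + L → E + X (k = 0.00535 M⁻¹ s⁻¹)
    Z + J → L + X (k = 0.0511 M⁻¹ s⁻¹)
    J + X ⇌ G, settled at all times (K = 51.5 M⁻¹)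
    J + E ⇌ D + X (K = 2.20, k = 0.0387 M⁻¹ s⁻¹)

Read back by the same count, the flask's 58.0 % of Z left gave a fade constant of 0.101 min⁻¹. Part of the reason the flask stood at 42.0 % reacted at 15 min was the drawn-out feeding together with the time allowed: with J given at once the flask reached 58.7 %, and with ten times the time it reached 84.2 %.

For the neighbour with 0.013 M of Z, the equivalents held, so I scaled the constant to 0.0312 min⁻¹, and two passes gave 18.3 %. That neighbour computed to 21.2 %, above my reckoning, with 91.1 % free.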